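Rings are lettered A–G from the 2,4,6-trihydroxyphenoxy end to the 3,4,5-trihydroxyphenoxy end; central ring D carries O-aryl at C1 (from ring C) and C2 (from ring E), OH at C3–C5 and H at C6.
Cuts: first the fifteen O–methyl bonds, then both aryl–O bonds at D-C1 and D-C2 together. The C4/C5 catechol of ring D is read as an o-quinone whose two β-carbons are exactly C1 and C2, so 4,5-dibromo-3-methoxy-1,2-benzoquinone can take up the ABC and EFG phenols by two addition–eliminations.
Each arm is cut at its diaryl ether bonds, all of which join a di-ortho-methoxy phenol oxygen to an aryl carbon with free ortho positions (Ullmann coupling, and one Chan–Lam coupling where an aryl bromide has to survive).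
Forward: ABC phenol (steps 1–5), EFG phenol (steps 6–9), quinone (steps 10–14), union on ring D (step 15), quinone reduction and global demethylation (steps 16–17); a chain is joined and no ring is formed.
The quinone's bromine positions are fixed by starting from symmetrical 4,5-dibromocatechol and adding the third oxygen by ortho-metalation, because electrophilic dibromination of 3-methoxycatechol is expected to go to C4/C6 instead.
The target is achiral and has no stereocentre, so no stereochemistry has to be set.

Key step: step 15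

Remark: 2,6-dimethoxyhydroquinone and 4,5-dibromocatechol are taken as purchasable (otherwise one operation each from 2,6-dimethoxy-1,4-benzoquinone with dithionite and from catechol with two equivalents of bromine).

Step 1
Reactants: 1 4-bromo-2,6-dimethoxyphenol
Product: 2 2-(benzyloxy)-5-bromo-1,3-dimethoxybenzene
Conditions: BnBr, K2CO3, DMF, 60 °C
Reagents that add atoms: benzyl bromide BrCc1ccccc1
Why: Williamson etherification masks the hindered OH as a benzyl ether that survives copper catalysis and is later removed by hydrogenolysis without touching methyl or diaryl ethers.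

Step 2
Reactants: 3 2,4,6-trimethoxyphenol; 2 2-(benzyloxy)-5-bromo-1,3-dimethoxybenzene
Product: 4 2-(benzyloxy)-1,3-dimethoxy-5-(2,4,6-trimethoxyphenoxy)benzene
Conditions: CuI (10 mol %), picolinic acid (20 mol %), K3PO4, DMSO, 100 °C, Ar
Reagents that add atoms: none
Why: Ligand-accelerated Ullmann diaryl ether synthesis, using the Cu(I)/picolinate system suited to di-ortho-substituted phenols, should join the hindered phenoxide of 3 to the bromide of 2, whose two ortho positions are free.

Step 3
Reactants: 4 2-(benzyloxy)-1,3-dimethoxy-5-(2,4,6-trimethoxyphenoxy)benzene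
Product: 5 2,6-dimethoxy-4-(2,4,6-trimethoxyphenoxy)phenol
Conditions: H2 (1 atm), 10% Pd/C, EtOAc–MeOH, rt
Reagents that add atoms: none
Why: Hydrogenolysis of the benzyl ether frees the di-ortho-methoxy phenol, and the molecule holds no halogen or other reducible group at this stage.

Step 4
Reactants: 5 2,6-dimethoxy-4-(2,4,6-trimethoxyphenoxy)phenol; 2 2-(benzyloxy)-5-bromo-1,3-dimethoxybenzene
Product: 6 2-(benzyloxy)-5-[2,6-dimethoxy-4-(2,4,6-trimethoxyphenoxy)phenoxy]-1,3-dimethoxybenzene
Conditions: CuI (10 mol %), picolinic acid (20 mol %), K3PO4, DMSO, 100 °C, Ar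
Reagents that add atoms: none
Why: A second Ullmann etherification of the same type, since the phenol of 5 sits in the same di-ortho-methoxy environment as that of 3.

Step 5
Reactants: 6 2-(benzyloxy)-5-[2,6-dimethoxy-4-(2,4,6-trimethoxyphenoxy)phenoxy]-1,3-dimethoxybenzene
Product: 7 4-[2,6-dimethoxy-4-(2,4,6-trimethoxyphenoxy)phenoxy]-2,6-dimethoxyphenol (ABC phenol)
Conditions: H2 (1 atm), 10% Pd/C, EtOAc–MeOH, rt
Reagents that add atoms: none
Why: Benzyl ether hydrogenolysis as in step 3 should give the ABC phenol with its free OH on ring C between two methoxy groups.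

Step 6
Reactants: 8 2,6-dimethoxybenzene-1,4-diol (2,6-dimethoxyhydroquinone)
Product: 9 4-(benzyloxy)-2,6-dimethoxyphenol
Conditions: BnBr (1.0 equiv), K2CO3 (1.0 equiv), degassed DMF, 0 °C → rt, Ar
Reagents that add atoms: benzyl bromide BrCc1ccccc1
Why: Williamson etherification should occur at the 4-OH, which is less hindered and more acidic than the 1-OH lying between two methoxy groups, so one equivalent of base and halide leaves the hindered OH free.

Step 7
Reactants: 10 3,4,5-trimethoxyphenylboronic acid; 1 4-bromo-2,6-dimethoxyphenol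
Product: 11 5-(4-bromo-2,6-dimethoxyphenoxy)-1,2,3-trimethoxybenzene
Conditions: Cu(OAc)2 (1.0 equiv), pyridine, 4 Å MS, CH2Cl2, dry air (O2 as terminal oxidant), rt
Reagents that add atoms: none
Why: Chan–Lam oxidative coupling forms the aryl–O bond at room temperature and leaves the C–Br bond of 1 untouched, whereas an Ullmann coupling would let 1 condense with itself.

Step 8
Reactants: 11 5-(4-bromo-2,6-dimethoxyphenoxy)-1,2,3-trimethoxybenzene; 9 4-(benzyloxy)-2,6-dimethoxyphenol
Product: 12 5-(benzyloxy)-2-[3,5-dimethoxy-4-(3,4,5-trimethoxyphenoxy)phenoxy]-1,3-dimethoxybenzene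
Conditions: CuI (10 mol %), picolinic acid (20 mol %), K3PO4, DMSO, 100 °C, Ar
Reagents that add atoms: none
Why: Ullmann etherification of the same type as steps 2 and 4, joining a di-ortho-methoxy phenoxide to a bromide with two free ortho positions.

Step 9
Reactants: 12 5-(benzyloxy)-2-[3,5-dimethoxy-4-(3,4,5-trimethoxyphenoxy)phenoxy]-1,3-dimethoxybenzene
Product: 13 4-[3,5-dimethoxy-4-(3,4,5-trimethoxyphenoxy)phenoxy]-3,5-dimethoxyphenol (EFG phenol)
Conditions: H2 (1 atm), 10% Pd/C, EtOAc–MeOH, rt
Reagents that add atoms: none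
Why: Benzyl ether hydrogenolysis should give the EFG phenol with its free OH on ring E para to the ether and both ortho positions unsubstituted.

Step 10
Reactants: 14 4,5-dibromobenzene-1,2-diol
Product: 15 5,6-dibromo-2,2-dimethyl-1,3-benzodioxole
Conditions: 2,2-dimethoxypropane, TsOH·H2O (cat.), toluene, reflux with removal of MeOH
Reagents that add atoms: 2,2-dimethoxypropane COC(C)(C)OC
Why: Acid-catalysed transketalisation gives the catechol acetonide, which is inert to amide bases and can later be removed with aqueous acid without cleaving a methyl ether.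

Step 11
Reactants: 15 5,6-dibromo-2,2-dimethyl-1,3-benzodioxole
Product: 17 5,6-dibromo-2,2-dimethyl-1,3-benzodioxol-4-ol, via diisopropyl arylboronate 16 (not isolated)
Conditions: LDA added to 15 and B(OiPr)3, THF, −78 °C; then AcOH, 30% H2O2, 0 °C → rt
Reagents that add atoms: hydrogen peroxide OO
Why: The two ring hydrogens of 15 are equivalent and each lies between a ring oxygen and a bromine, so directed ortho-lithiation can only occur at the wanted carbon; in situ trapping as the borate forestalls aryne formation and halogen migration, and peroxide oxidation of the C–B bond gives the phenol.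

Step 12
Reactants: 17 5,6-dibromo-2,2-dimethyl-1,3-benzodioxol-4-ol
Product: 18 5,6-dibromo-4-methoxy-2,2-dimethyl-1,3-benzodioxole
Conditions: MeI, K2CO3, DMF, rt
Reagents that add atoms: iodomethane CI
Why: Williamson methylation of the phenoxide installs the one methyl ether that ring D keeps until the end, on the oxygen next to a bromine.

Step 13
Reactants: 18 5,6-dibromo-4-methoxy-2,2-dimethyl-1,3-benzodioxole
Product: 19 4,5-dibromo-3-methoxybenzene-1,2-diol
Conditions: TFA–H2O (9:1), 40 °C
Reagents that add atoms: none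
Why: Acid hydrolysis of the catechol acetonide should free the 1,2-diol while the aryl methyl ether and the C–Br bonds are inert to aqueous acid.

Step 14
Reactants: 19 4,5-dibromo-3-methoxybenzene-1,2-diol
Product: 20 4,5-dibromo-3-methoxy-1,2-benzoquinone
Conditions: Ag2O, Na2SO4, Et2O, 0 °C, dark; filtered and used at once
Reagents that add atoms: none
Why: Silver(I) oxide oxidises the catechol to the o-quinone under neutral, anhydrous conditions, and filtration leaves a solution free of any nucleophile or reductant.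

Step 15
Reactants: 20 4,5-dibromo-3-methoxy-1,2-benzoquinone; 7 4-[2,6-dimethoxy-4-(2,4,6-trimethoxyphenoxy)phenoxy]-2,6-dimethoxyphenol; 13 4-[3,5-dimethoxy-4-(3,4,5-trimethoxyphenoxy)phenoxy]-3,5-dimethoxyphenol
Product: 22 3-methoxy-5-(ArABC-oxy)-4-(ArEFG-oxy)-1,2-benzoquinone [ArABC-O = aryloxy group of 7; ArEFG-O = aryloxy group of 13], via 5-aryloxy-4-bromoquinone 21 (not isolated)
Conditions: caesium phenoxide of 7 (7, Cs2CO3, 4 Å MS, DMF, rt) added dropwise to 20 in THF–DMF, −40 °C, Ar, dark; then caesium phenoxide of 13 (13, Cs2CO3, DMF), −40 → 0 °C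
Reagents that add atoms: none
Why: The phenoxide of 7 adds to quinone C5 (ring D C1), the β-carbon of the C6=C5–C1=O enone, and the enolate expels bromide to restore the quinone as vinylogous aryl ester 21; the phenoxide of 13 then does the same at C4 (ring D C2, β to C2=O) to give 22, so both aryl–O bonds of ring D form without a metal. The closest known reaction is displacement of halide from halogenated quinones (chloranil, 2,3-dichloro-1,4-naphthoquinone, o-chloranil) by phenoxides and catecholates. No ring is closed and no stereocentre is created. The step needs site order, which the substrate supplies: the C3 methoxy group feeds electron density to C4 and C6 and C4 is flanked by OMe and Br, so the first phenoxide goes to C5, and being di-ortho-methoxylated it is too hindered to follow on at C4, which is left for the ortho-unsubstituted phenoxide of 13. It also needs O- rather than C-attack by 13, whose ring E is a phloroglucinol-type nucleophile with two free ortho carbons; a caesium phenoxide in a dipolar aprotic medium reacts at oxygen, while 7 has no free ortho or para carbon at all. Electron transfer from the phenoxides to the quinone is the competing process and is held back by low temperature and slow addition to the quinone; any 22 reduced in the flask is not lost, because step 16 reduces it anyway.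

Step 16
Reactants: 22 3-methoxy-5-(ArABC-oxy)-4-(ArEFG-oxy)-1,2-benzoquinone
Product: 23 3-methoxy-5-(ArABC-oxy)-4-(ArEFG-oxy)benzene-1,2-diol
Conditions: Na2S2O4, THF–H2O, rt, Ar
Reagents that add atoms: none
Why: Dithionite reduces the o-quinone to the catechol, restoring aromatic ring D with its full oxygen pattern and H at C6.

Step 17
Reactants: 23 3-methoxy-5-(ArABC-oxy)-4-(ArEFG-oxy)benzene-1,2-diol
Product: 24 CNP0304148.0 (heptadecahydroxy heptaphenyl hexaether, the target)
Conditions: BBr3 (about 3 equiv per OMe), CH2Cl2, −78 °C → rt; then degassed H2O, 0 °C, Ar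
Reagents that add atoms: none
Why: Boron tribromide cleaves all fifteen aryl methyl ethers by bromide attack on the O-methyl carbon of the borane complex, while the diaryl ether oxygens carry no sp3 carbon and are not cleaved.

Compound list
1 | 4-bromo-2,6-dimethoxyphenol | COc1cc(Br)cc(OC)c1O | starting material
2 | 2-(benzyloxy)-5-bromo-1,3-dimethoxybenzene | COc1cc(Br)cc(OC)c1OCc1ccccc1 | intermediate
3 | 2,4,6-trimethoxyphenol | COc1cc(OC)c(O)c(OC)c1 | starting material
4 | 2-(benzyloxy)-1,3-dimethoxy-5-(2,4,6-trimethoxyphenoxy)benzene | COc1cc(OC)c(Oc2cc(OC)c(OCc3ccccc3)c(OC)c2)c(OC)c1 | intermediate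
5 | 2,6-dimethoxy-4-(2,4,6-trimethoxyphenoxy)phenol | COc1cc(OC)c(Oc2cc(OC)c(O)c(OC)c2)c(OC)c1 | intermediate
6 | 2-(benzyloxy)-5-[2,6-dimethoxy-4-(2,4,6-trimethoxyphenoxy)phenoxy]-1,3-dimethoxybenzene | COc1cc(OC)c(Oc2cc(OC)c(Oc3cc(OC)c(OCc4ccccc4)c(OC)c3)c(OC)c2)c(OC)c1 | intermediate
7 | 4-[2,6-dimethoxy-4-(2,4,6-trimethoxyphenoxy)phenoxy]-2,6-dimethoxyphenol (ABC phenol) | COc1cc(OC)c(Oc2cc(OC)c(Oc3cc(OC)c(O)c(OC)c3)c(OC)c2)c(OC)c1 | intermediate
8 | 2,6-dimethoxybenzene-1,4-diol | COc1cc(O)cc(OC)c1O | starting material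
9 | 4-(benzyloxy)-2,6-dimethoxyphenol | COc1cc(OCc2ccccc2)cc(OC)c1O | intermediate
10 | 3,4,5-trimethoxyphenylboronic acid | COc1cc(B(O)O)cc(OC)c1OC | starting material
11 | 5-(4-bromo-2,6-dimethoxyphenoxy)-1,2,3-trimethoxybenzene | COc1cc(Oc2c(OC)cc(Br)cc2OC)cc(OC)c1OC | intermediate
12 | 5-(benzyloxy)-2-[3,5-dimethoxy-4-(3,4,5-trimethoxyphenoxy)phenoxy]-1,3-dimethoxybenzene | COc1cc(OCc2ccccc2)cc(OC)c1Oc1cc(OC)c(Oc2cc(OC)c(OC)c(OC)c2)c(OC)c1 | intermediate
13 | 4-[3,5-dimethoxy-4-(3,4,5-trimethoxyphenoxy)phenoxy]-3,5-dimethoxyphenol (EFG phenol) | Oc1cc(OC)c(Oc2cc(OC)c(Oc3cc(OC)c(OC)c(OC)c3)c(OC)c2)c(OC)c1 | intermediate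
14 | 4,5-dibromobenzene-1,2-diol | Oc1cc(Br)c(Br)cc1O | starting material
15 | 5,6-dibromo-2,2-dimethyl-1,3-benzodioxole | CC1(C)Oc2cc(Br)c(Br)cc2O1 | intermediate
16 | diisopropyl (5,6-dibromo-2,2-dimethyl-1,3-benzodioxol-4-yl)boronate (formed in the flask) | CC(C)OB(OC(C)C)c1c(Br)c(Br)cc2OC(C)(C)Oc12 | intermediate
17 | 5,6-dibromo-2,2-dimethyl-1,3-benzodioxol-4-ol | CC1(C)Oc2cc(Br)c(Br)c(O)c2O1 | intermediate
18 | 5,6-dibromo-4-methoxy-2,2-dimethyl-1,3-benzodioxole | COc1c(Br)c(Br)cc2OC(C)(C)Oc12 | intermediate
19 | 4,5-dibromo-3-methoxybenzene-1,2-diol | COc1c(O)c(O)cc(Br)c1Br | intermediate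
20 | 4,5-dibromo-3-methoxy-1,2-benzoquinone | COC1=C(Br)C(Br)=CC(=O)C1=O | intermediate
21 | 4-bromo-3-methoxy-5-(ArABC-oxy)-1,2-benzoquinone (formed in the flask) | COc1cc(OC)c(Oc2cc(OC)c(Oc3cc(OC)c(OC4=CC(=O)C(=O)C(OC)=C4Br)c(OC)c3)c(OC)c2)c(OC)c1 | intermediate
22 | 3-methoxy-5-(ArABC-oxy)-4-(ArEFG-oxy)-1,2-benzoquinone (heptamer with ring D as o-quinone) | COc1cc(OC)c(Oc2cc(OC)c(Oc3cc(OC)c(OC4=CC(=O)C(=O)C(OC)=C4Oc4cc(OC)c(Oc5cc(OC)c(Oc6cc(OC)c(OC)c(OC)c6)c(OC)c5)c(OC)c4)c(OC)c3)c(OC)c2)c(OC)c1 | intermediate
23 | 3-methoxy-5-(ArABC-oxy)-4-(ArEFG-oxy)benzene-1,2-diol (heptamer with ring D as catechol) | COc1cc(OC)c(Oc2cc(OC)c(Oc3cc(OC)c(Oc4cc(O)c(O)c(OC)c4Oc4cc(OC)c(Oc5cc(OC)c(Oc6cc(OC)c(OC)c(OC)c6)c(OC)c5)c(OC)c4)c(OC)c3)c(OC)c2)c(OC)c1 | intermediate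
24 | CNP0304148.0 (all seventeen oxygens not in ether bridges as free OH) | Oc1cc(O)c(Oc2cc(O)c(Oc3cc(O)c(Oc4cc(O)c(O)c(O)c4Oc4cc(O)c(Oc5cc(O)c(Oc6cc(O)c(O)c(O)c6)c(O)c5)c(O)c4)c(O)c3)c(O)c2)c(O)c1 | target

Total step count: 17
Longest linear sequence: 8 steps (1 → 2 → 4 → 5 → 6 → 7 → 22 → 23 → 24; the quinone branch 14 → 15 → 17 → 18 → 19 → 20 → 22 → 23 → 24 is equally long)

Steps most likely to fail

Step 15. Electron transfer from the electron-rich phenoxides to the quinone, carbon attack by ring E of the second phenoxide, and exchange of the aryloxy group already at C5 may outrun the two substitutions. The fallback gives up the quinone oxidation level and sets out from aryl dibromide 18 with the same phenols 7 and 13. A Cu-catalysed Ullmann etherification of 18 with the hindered phenol 7 (CuI, picolinic acid, K3PO4, DMSO, 110 °C) should take the bromide that has a free ortho position and give 5-bromo-4-methoxy-2,2-dimethyl-6-(ArABC-oxy)-1,3-benzodioxole F1. A second Ullmann coupling of F1 with the ortho-unsubstituted phenol 13 (same catalyst, 120 °C) should give 4-methoxy-2,2-dimethyl-6-(ArABC-oxy)-5-(ArEFG-oxy)-1,3-benzodioxole F2. Cleavage of the acetonide with TFA–H2O then comes back to the route at catechol 23.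

Step 7. Oxidation of the electron-rich phenol 1 by Cu(II)/O2, together with protodeboronation or homocoupling of 10, may consume both partners before the hindered phenoxide couples. The fallback is a metal-free O-arylation that sets out from 1. Commercial 5-iodo-1,2,3-trimethoxybenzene is converted in one pot (mCPBA, TsOH·H2O, then 1,3,5-trimethoxybenzene) into (3,4,5-trimethoxyphenyl)(2,4,6-trimethoxyphenyl)iodonium tosylate F3. With 1 and K2CO3 in toluene at rt–50 °C this should transfer the 3,4,5-trimethoxyphenyl group to the phenoxide oxygen by ligand coupling on iodine(III), the 2,4,6-trimethoxyphenyl group acting as the non-transferred ligand and the aryl bromide being inert. The sequence comes back to the route at 11.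

Step 17. Incomplete cleavage of the fifteen methyl ethers and air oxidation of the free polyphenol (ring D above all) during isolation may erode the last step. The fallback separates ether cleavage from isolation and sets out from 23. After BBr3 treatment and removal of volatiles the crude polyphenol is acetylated at once (Ac2O, pyridine, DMAP) to the heptadecaacetate of the target F4, which is stable and can be chromatographed; fractions still carrying methyl ethers can be resubmitted to BBr3. Transesterification (catalytic NaOMe, degassed MeOH, then acidic resin) comes back to the route at 24.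

Further compounds
F1 | step 15 | 5-bromo-4-methoxy-2,2-dimethyl-6-(ArABC-oxy)-1,3-benzodioxole | COc1cc(OC)c(Oc2cc(OC)c(Oc3cc(OC)c(Oc4cc5OC(C)(C)Oc5c(OC)c4Br)c(OC)c3)c(OC)c2)c(OC)c1
F2 | step 15 | 4-methoxy-2,2-dimethyl-6-(ArABC-oxy)-5-(ArEFG-oxy)-1,3-benzodioxole | COc1cc(OC)c(Oc2cc(OC)c(Oc3cc(OC)c(Oc4cc5OC(C)(C)Oc5c(OC)c4Oc4cc(OC)c(Oc5cc(OC)c(Oc6cc(OC)c(OC)c(OC)c6)c(OC)c5)c(OC)c4)c(OC)c3)c(OC)c2)c(OC)c1
F3 | step 7 | (3,4,5-trimethoxyphenyl)(2,4,6-trimethoxyphenyl)iodonium tosylate | COc1cc(OC)c([I+]c2cc(OC)c(OC)c(OC)c2)c(OC)c1.Cc1ccc(cc1)S([O-])(=O)=O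
F4 | step 17 | heptadecaacetate of the target | CC(=O)Oc1cc(OC(C)=O)c(Oc2cc(OC(C)=O)c(Oc3cc(OC(C)=O)c(Oc4cc(OC(C)=O)c(OC(C)=O)c(OC(C)=O)c4Oc4cc(OC(C)=O)c(Oc5cc(OC(C)=O)c(Oc6cc(OC(C)=O)c(OC(C)=O)c(OC(C)=O)c6)c(OC(C)=O)c5)c(OC(C)=O)c4)c(OC(C)=O)c3)c(OC(C)=O)c2)c(OC(C)=O)c1
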